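The earlier runs and the new flask are simulated for an exercise; the scatter is artificial.

Start from the product and follow one molecule of coupling partner to its end; that is the way to read the south flask, carried on to 4.0 d.

| setting | south | south-west | flask |
|---|---|---|---|
| substrate | 0.076 M | 0.076 M | 0.076 M |
| coupling partner | 0.0532 M | 0.11 M | 0.0532 M |
| initiator | 3.8 mM | 3.8 mM | 3.8 mM |
| temperature | 25 °C | 20 °C | 25 °C |
| remark | the very flask that is asked about, followed so far | run made earlier |  |
| time |  |  | 4.0 d |

- south (time / h: product / %): 10.0: 51.7; 25.0: 66.8; 50.0: 69.4; 72.0: 70.9
- south-west (time / h: product / %): 0.333: 3.2; 0.667: 6.6; 1.50: 14.3; 4.00: 33.3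

(each reading ± 1 percentage point)

- product, in percent of the substrate first charged, at 4.0 d
- what to do for the largest gain in product; "none" if nothing gains more than 2 percentage points (autumn / winter / spring / midnight / none)
- product present, in percent of the substrate first charged, after autumn
- product present, in percent of the substrate first charged, after spring

- autumn: at 4.0 d take out 90% of the by-product then present, then wait 4.0 d
- winter: change nothing and wait 4.0 d more
- spring: at 4.0 d raise the temperature by 25 K, then wait 4.0 d
- midnight: at 4.0 d add coupling partner, 100% of the amount charged, then wait 4.0 d

- what is added takes up no volume worth counting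
- a reading or a percentage of product counts all its forms, free or not

Take the main step first: substrate and coupling partner give product and by-product, one each. In the south flask c(coupling partner)/c(substrate) is 70.0%: call this the partner ceiling, the share of the charged substrate that the coupling partner can turn into product at one each. The coupling partner is then the limiting reagent. Test it. The south reading at 72.0 h stands 0.9 percentage points above the ceiling, less than the scatter of 1 point, so read each partner molecule as ending in product.

Now add time. The gap to the ceiling shrinks from 18 points at 10.0 h to 3.2 points at 25.0 h, a reading of 0.116 h⁻¹. Carry that to 4.0 d: the gap is 8.3 × 10⁻⁴ points, far under the scatter. So time leaves the number at the ceiling.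

Add the rest. Initiator is charged at 5.00% of the substrate, yet the first south reading is ten times that, so initiator is no one-for-one reagent. Treat it as a starter that bears on speed and leave the ceiling where it is. The south readings do not fall between 50.0 h and 72.0 h, so assume no loss of product.

My reckoning is therefore 70.0% now, and the same after autumn, winter or spring. Midnight doubles the partner and lifts the ceiling to 140%, above what the substrate allows, so expect 100%.

The forecast gives 70% now, midnight as best, and 70.2% and 70.2% after autumn and spring: “Removing by-product, waiting or heating therefore gains nothing”.

The flask gives 70.0%, and midnight is best, gaining 30 points and reaching 99.6%; autumn gives 70.0%, spring 70.0%. At 96.0 h the free coupling partner stands at 0% of its charge.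

    coupling partner + first chain carrier → product + second chain carrier (k = 2.70 × 10⁷ M⁻¹ h⁻¹, Ea = 33.0 kJ mol⁻¹)
    initiator → 2 initiating radical (k = 4.30 × 10⁻⁴ h⁻¹, Ea = 121 kJ mol⁻¹)
    crystals ⇌ product, rate k3*(cs3 - [product]) while solid is left; crystals form when [product] > cs3 (solubility = 30.0 mM, k = 0.800 h⁻¹)
    substrate + second chain carrier → by-product + first chain carrier (k = 2.20 × 10⁵ M⁻¹ s⁻¹, Ea = 12.0 kJ mol⁻¹)
    2 second chain carrier → ended chains B (k = 4.00 × 10⁸ M⁻¹ s⁻¹, Ea = 8.00 kJ mol⁻¹)
    substrate + initiating radical → capped initiator + first chain carrier (k = 7.30 × 10⁵ M⁻¹ s⁻¹, Ea = 21.0 kJ mol⁻¹)
    2 first chain carrier → ended chains A (k = 2.00 × 10⁷ M⁻¹ s⁻¹, Ea = 13.0 kJ mol⁻¹)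
    (constants at 25 °C)

Put the ceiling to a neighbour of the south flask, charged with 0.021 M of coupling partner and otherwise unchanged. Its ceiling is 27.6%, and that flask gives 27.6%.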